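**Retrosynthetic overview**

1. The target is a bicyclo[3.2.1]octan-8-one, numbered C1 (allyl bridgehead), C2 (CH2), C3 (CHOMe), C4 (CHOH), C5 (OMe bridgehead), C6 (CH-aryl), C7 (CHMe), C8 (C=O). The plan rests on one feature: the aryl-bearing C6 is β to the C8 ketone through C5, and the carbinol C4 is the aldol carbon of that same C5, so aryl addition to a C5=C6 enone creates the enolate that closes the ring C1–C2–C3–C4–C5–C8.
2. Last disconnection: C6–aryl and C4–C5 together, back to a 2-methoxy-4-methylcyclopent-2-enone that carries allyl and a (2S)-2-methoxy-3-oxopropyl chain on the quaternary C1, plus 3,4,5-trimethoxyphenylboronic acid.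
3. The 2-methoxy enone comes from the plain enone (epoxidation, then methoxide). C1 is built by two α′-alkylations of (S)-4-methylcyclopent-2-enone: first a glycerol-derived triflate that brings C2–C4 with C3 already set, then allyl bromide anti to the C7 methyl.
4. (S)-4-Methylcyclopent-2-enone comes from (S)-4-silyloxycyclopent-2-enone (cuprate addition, elimination), so that the α′-carbon next to the methyl-bearing carbon is the only site that can be enolised; the triflate comes from (R)-3-(benzyloxy)propane-1,2-diol.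
5. Ring order: the cyclopentane ring C1–C8–C5–C6–C7 is bought; the six-membered ring C1–C2–C3–C4–C5–C8 forms last and completes the bicycle.

Key step: step 13

Assumption: the C1–C8 numbering above is kept for the monocyclic intermediates, and both chiral starting materials are taken as purchasable in enantiopure form.

**Route**

Step 1
Reactants: 1 (R)-3-(benzyloxy)propane-1,2-diol
Product: 2 (S)-1-(benzyloxy)-3-[(tert-butyldiphenylsilyl)oxy]propan-2-ol
Conditions: TBDPSCl, imidazole, CH2Cl2, 0 °C
Reagents that add atoms: tert-butyl(chloro)diphenylsilane, CC(C)(C)[Si](Cl)(c1ccccc1)c1ccccc1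
Why: Silyl ether formation with the bulky chlorosilane is selective for the primary hydroxyl of the 1,2-diol and leaves the secondary carbinol, the future C3, untouched.

Step 2
Reactants: 2 (S)-1-(benzyloxy)-3-[(tert-butyldiphenylsilyl)oxy]propan-2-ol
Product: 3 tert-butyl{[(2S)-3-(benzyloxy)-2-methoxypropyl]oxy}diphenylsilane
Conditions: Me3OBF4, 1,8-bis(dimethylamino)naphthalene, CH2Cl2, 0 °C to rt
Reagents that add atoms: trimethyloxonium tetrafluoroborate, C[O+](C)C.F[B-](F)(F)F
Why: O-Methylation with Meerwein's salt and a non-nucleophilic base alkylates the neutral alcohol, so no alkoxide is formed and 1,2-silyl migration is excluded; the stereocentre is not touched.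

Step 3
Reactants: 3 tert-butyl{[(2S)-3-(benzyloxy)-2-methoxypropyl]oxy}diphenylsilane
Product: 4 (2S)-3-[(tert-butyldiphenylsilyl)oxy]-2-methoxypropan-1-ol
Conditions: H2 (1 atm), 10% Pd/C, EtOAc, rt
Reagents that add atoms: none
Why: Hydrogenolysis of the benzyl ether frees the primary alcohol while the silyl and methyl ethers are inert.

Step 4
Reactants: 4 (2S)-3-[(tert-butyldiphenylsilyl)oxy]-2-methoxypropan-1-ol
Product: 5 (2R)-3-[(tert-butyldiphenylsilyl)oxy]-2-methoxypropyl trifluoromethanesulfonate
Conditions: Tf2O, 2,6-lutidine, CH2Cl2, −78 °C; cold aqueous work-up, used at once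
Reagents that add atoms: trifluoromethanesulfonic anhydride, O=S(=O)(OS(=O)(=O)C(F)(F)F)C(F)(F)F
Why: Sulfonate ester formation gives a primary triflate that should alkylate a ketone enolate at low temperature despite β-branching and the β-methoxy group, where the corresponding iodide would be sluggish.

Step 5
Reactants: 6 (S)-4-[(tert-butyldimethylsilyl)oxy]cyclopent-2-en-1-one
Product: 8 (3S,4S)-4-[(tert-butyldimethylsilyl)oxy]-3-methylcyclopentan-1-one, via lithium enolate 7 (not isolated)
Conditions: Me2CuLi (MeLi, CuI), Et2O, −78 °C; then aq. NH4Cl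
Reagents that add atoms: lithium dimethylcuprate, [Li+].C[Cu-]C
Why: Gilman cuprate conjugate addition to the 4-silyloxycyclopentenone takes place anti to the silyloxy group, which sets the methyl stereocentre (C7) from the purchased stereocentre.

Step 6
Reactants: 8 (3S,4S)-4-[(tert-butyldimethylsilyl)oxy]-3-methylcyclopentan-1-one
Product: 9 (S)-4-methylcyclopent-2-en-1-one
Conditions: DBU, CH2Cl2, 0 °C, stopped at full conversion; product kept in solution (volatile)
Reagents that add atoms: none
Why: E1cB β-elimination of silanol from the β-silyloxy ketone gives the enone in which the α′-carbon next to the methyl-bearing carbon is the only kinetically enolisable site, which fixes the regiochemistry of both alkylations that follow.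

Step 7
Reactants: 9 (S)-4-methylcyclopent-2-en-1-one, 5 (2R)-3-[(tert-butyldiphenylsilyl)oxy]-2-methoxypropyl trifluoromethanesulfonate
Product: 11 (4R,5S)-5-[(2S)-3-[(tert-butyldiphenylsilyl)oxy]-2-methoxypropyl]-4-methylcyclopent-2-en-1-one, via lithium dienolate 10 (not isolated)
Conditions: LiN(i-Pr)2, THF, −78 °C (9 added to the base); then 5, −78 to −40 °C
Reagents that add atoms: none
Why: Kinetic α′-deprotonation gives the cross-conjugated dienolate, which undergoes SN2 enolate alkylation by the primary triflate anti to the neighbouring methyl; this ring centre is reset in step 8 and the side-chain stereocentre is carried in unchanged.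

Step 8
Reactants: 11 (4R,5S)-5-[(2S)-3-[(tert-butyldiphenylsilyl)oxy]-2-methoxypropyl]-4-methylcyclopent-2-en-1-one, 12 allyl bromide
Product: 14 (4R,5R)-5-allyl-5-[(2S)-3-[(tert-butyldiphenylsilyl)oxy]-2-methoxypropyl]-4-methylcyclopent-2-en-1-one, via lithium dienolate 13 (not isolated)
Conditions: LiN(i-Pr)2, THF, −78 °C; then allyl bromide, DMPU, −78 to −30 °C
Reagents that add atoms: none
Why: A second kinetic α′-enolisation and enolate allylation forms the quaternary C1, the allyl bromide approaching the planar dienolate anti to the adjacent C7 methyl so that allyl ends trans and the methoxypropyl chain cis to methyl.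

Step 9
Reactants: 14 (4R,5R)-5-allyl-5-[(2S)-3-[(tert-butyldiphenylsilyl)oxy]-2-methoxypropyl]-4-methylcyclopent-2-en-1-one
Product: 15 2,3-epoxide of 14 (oxirane anti to the C7 methyl): 3-allyl-3-[(2S)-3-[(tert-butyldiphenylsilyl)oxy]-2-methoxypropyl]-4-methyl-6-oxabicyclo[3.1.0]hexan-2-one
Conditions: 30% H2O2, NaOH, MeOH, 0 °C
Reagents that add atoms: hydrogen peroxide, OO
Why: Weitz–Scheffer nucleophilic epoxidation attacks only the electron-poor enone double bond, anti to the C7 methyl, and leaves the allyl group alone; both new centres are removed in step 10.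

Step 10
Reactants: 15 2,3-epoxide of 14
Product: 17 (4R,5R)-5-allyl-5-[(2S)-3-[(tert-butyldiphenylsilyl)oxy]-2-methoxypropyl]-2-methoxy-4-methylcyclopent-2-en-1-one, via hydroxy methoxy ketone 16 (not isolated)
Conditions: NaOMe, MeOH, 0 °C to rt
Reagents that add atoms: sodium methoxide, [Na+].[O-]C
Why: Methoxide opens the α,β-epoxy ketone at the α-carbon C5 and the β-hydroxy ketone dehydrates by E1cB, the known base-mediated conversion of epoxy ketones into 2-alkoxy enones; C1 is quaternary, so no α′-enolisation can interfere.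

Step 11
Reactants: 17 (4R,5R)-5-allyl-5-[(2S)-3-[(tert-butyldiphenylsilyl)oxy]-2-methoxypropyl]-2-methoxy-4-methylcyclopent-2-en-1-one
Product: 18 (4R,5R)-5-allyl-5-[(2S)-3-hydroxy-2-methoxypropyl]-2-methoxy-4-methylcyclopent-2-en-1-one
Conditions: Bu4NF, AcOH, THF, 0 °C to rt
Reagents that add atoms: none
Why: Fluoride cleavage of the silyl ether, buffered with acetic acid so that the γ-stereocentre C7 of the enone does not meet a strong base.

Step 12
Reactants: 18 (4R,5R)-5-allyl-5-[(2S)-3-hydroxy-2-methoxypropyl]-2-methoxy-4-methylcyclopent-2-en-1-one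
Product: 19 (4R,5R)-5-allyl-2-methoxy-5-[(2S)-2-methoxy-3-oxopropyl]-4-methylcyclopent-2-en-1-one
Conditions: Dess–Martin periodinane, pyridine, CH2Cl2, 0 °C to rt; used without chromatography
Reagents that add atoms: none
Why: Dess–Martin oxidation under buffered, non-aqueous conditions should give the α-methoxy aldehyde without epimerising C3 or hydrolysing the enol ether.

Step 13
Reactants: 19 (4R,5R)-5-allyl-2-methoxy-5-[(2S)-2-methoxy-3-oxopropyl]-4-methylcyclopent-2-en-1-one, 20 3,4,5-trimethoxyphenylboronic acid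
Product: 23 (1R,3S,4S,5S,6S,7R)-1-allyl-4-hydroxy-3,5-dimethoxy-7-methyl-6-(3,4,5-trimethoxyphenyl)bicyclo[3.2.1]octan-8-one (overview numbering), via rhodium enolate 21 (not isolated), via rhodium aldolate 22 (not isolated)
Conditions: 20 (2.5 equiv), [Rh(cod)OH]2 (3 mol%), 2,2'-bis(diphenylphosphino)-1,1'-biphenyl (7 mol%), 1,4-dioxane/H2O (20:1), 50 °C
Reagents that add atoms: none
Why: Proposed new method: transmetalation of the boronic acid to the hydroxo–rhodium bisphosphine complex gives an aryl–rhodium species that inserts the C5=C6 bond (aryl to C6) and leaves the oxa-π-allyl rhodium enolate 21, whose C5 adds to the tethered aldehyde carbon C4 before protonation, and hydrolysis of the rhodium aldolate 22 returns the hydroxo–rhodium catalyst. The closest known reaction type is the rhodium-catalysed conjugate addition–aldol cyclisation of arylboronic acids with enones that carry a tethered ketone, which has not been shown for a 2-alkoxycyclopentenone, for a tetrasubstituted enolate that must form a fully substituted carbon, or for a bridging closure onto an aldehyde. The six-membered ring C1–C2–C3–C4–C5–C8 closes by a 6-(enolendo)-exo-trig aldol across the cyclopentane ring. C6 is set by aryl delivery anti to the adjacent C7 methyl, C5 can bond only on the face that carries the C1 side chain, and C4 is set by a closed, rhodium-bridged chair-like transition state in which the aldehyde oxygen lies beside the enolate oxygen (the C3 methoxy group sits on the same side and equatorial), so that the hydroxyl ends syn to C8. The step needs the aryl–rhodium species to choose the enone over the aldehyde and the enolate to cyclise faster than it is protonated; the bisphosphine ligand (a poor promoter of aldehyde arylation), the low water content and the quaternary C1, which holds the aldehyde over C5, are meant to secure this.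

**Compound list**

1 | (R)-3-(benzyloxy)propane-1,2-diol | OC[C@@H](O)COCc1ccccc1 | starting material
2 | (S)-1-(benzyloxy)-3-[(tert-butyldiphenylsilyl)oxy]propan-2-ol | c1ccccc1COC[C@H](O)CO[Si](c1ccccc1)(c1ccccc1)C(C)(C)C | intermediate
3 | tert-butyl{[(2S)-3-(benzyloxy)-2-methoxypropyl]oxy}diphenylsilane | c1ccccc1COC[C@H](OC)CO[Si](c1ccccc1)(c1ccccc1)C(C)(C)C | intermediate
4 | (2S)-3-[(tert-butyldiphenylsilyl)oxy]-2-methoxypropan-1-ol | OC[C@H](OC)CO[Si](c1ccccc1)(c1ccccc1)C(C)(C)C | intermediate
5 | (2R)-3-[(tert-butyldiphenylsilyl)oxy]-2-methoxypropyl trifluoromethanesulfonate | FC(F)(F)S(=O)(=O)OC[C@H](OC)CO[Si](c1ccccc1)(c1ccccc1)C(C)(C)C | intermediate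
6 | (S)-4-[(tert-butyldimethylsilyl)oxy]cyclopent-2-en-1-one | O=C1C=C[C@@H](O[Si](C)(C)C(C)(C)C)C1 | starting material
7 | lithium (3S,4S)-4-[(tert-butyldimethylsilyl)oxy]-3-methylcyclopent-1-en-1-olate (not isolated) | [Li+].[O-]C1=C[C@H](C)[C@@H](O[Si](C)(C)C(C)(C)C)C1 | intermediate
8 | (3S,4S)-4-[(tert-butyldimethylsilyl)oxy]-3-methylcyclopentan-1-one | O=C1C[C@H](C)[C@@H](O[Si](C)(C)C(C)(C)C)C1 | intermediate
9 | (S)-4-methylcyclopent-2-en-1-one | O=C1C=C[C@@H](C)C1 | intermediate
10 | lithium (3R)-3-methylcyclopenta-1,4-dien-1-olate (not isolated) | [Li+].[O-]C1=C[C@H](C)C=C1 | intermediate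
11 | (4R,5S)-5-[(2S)-3-[(tert-butyldiphenylsilyl)oxy]-2-methoxypropyl]-4-methylcyclopent-2-en-1-one (4,5-trans) | O=C1C=C[C@@H](C)[C@@H]1C[C@H](OC)CO[Si](c1ccccc1)(c1ccccc1)C(C)(C)C | intermediate
12 | allyl bromide | C=CCBr | starting material
13 | lithium (3R)-2-[(2S)-3-[(tert-butyldiphenylsilyl)oxy]-2-methoxypropyl]-3-methylcyclopenta-1,4-dien-1-olate (not isolated) | [Li+].[O-]C1=C(C[C@H](OC)CO[Si](c2ccccc2)(c2ccccc2)C(C)(C)C)[C@H](C)C=C1 | intermediate
14 | (4R,5R)-5-allyl-5-[(2S)-3-[(tert-butyldiphenylsilyl)oxy]-2-methoxypropyl]-4-methylcyclopent-2-en-1-one (allyl trans to methyl) | C=CC[C@]1(C[C@H](OC)CO[Si](c2ccccc2)(c2ccccc2)C(C)(C)C)C(=O)C=C[C@H]1C | intermediate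
15 | 2,3-epoxide of 14, oxirane oxygen anti to the C7 methyl: 3-allyl-3-[(2S)-3-[(tert-butyldiphenylsilyl)oxy]-2-methoxypropyl]-4-methyl-6-oxabicyclo[3.1.0]hexan-2-one | C=CC[C@]1(C[C@H](OC)CO[Si](c2ccccc2)(c2ccccc2)C(C)(C)C)C(=O)[C@@H]2O[C@@H]2[C@H]1C | intermediate
16 | trans-3-hydroxy-2-methoxy ketone from opening of 15 at C5: 5-allyl-5-[(2S)-3-[(tert-butyldiphenylsilyl)oxy]-2-methoxypropyl]-3-hydroxy-2-methoxy-4-methylcyclopentan-1-one (not isolated) | C=CC[C@]1(C[C@H](OC)CO[Si](c2ccccc2)(c2ccccc2)C(C)(C)C)C(=O)[C@@H](OC)[C@H](O)[C@H]1C | intermediate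
17 | (4R,5R)-5-allyl-5-[(2S)-3-[(tert-butyldiphenylsilyl)oxy]-2-methoxypropyl]-2-methoxy-4-methylcyclopent-2-en-1-one | C=CC[C@]1(C[C@H](OC)CO[Si](c2ccccc2)(c2ccccc2)C(C)(C)C)C(=O)C(OC)=C[C@H]1C | intermediate
18 | (4R,5R)-5-allyl-5-[(2S)-3-hydroxy-2-methoxypropyl]-2-methoxy-4-methylcyclopent-2-en-1-one | C=CC[C@]1(C[C@H](OC)CO)C(=O)C(OC)=C[C@H]1C | intermediate
19 | (4R,5R)-5-allyl-2-methoxy-5-[(2S)-2-methoxy-3-oxopropyl]-4-methylcyclopent-2-en-1-one | C=CC[C@]1(C[C@H](OC)C=O)C(=O)C(OC)=C[C@H]1C | intermediate
20 | 3,4,5-trimethoxyphenylboronic acid | OB(O)c1cc(OC)c(OC)c(OC)c1 | starting material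
21 | O-bound monovalent rhodium enolate of the C6-arylated ketone, rhodium carrying 2,2'-bis(diphenylphosphino)biphenyl (not isolated) | C=CC[C@]1(C[C@H](OC)C=O)C(O[Rh-2]2[P+](c3ccccc3)(c3ccccc3)c3ccccc3-c3ccccc3[P+]2(c2ccccc2)c2ccccc2)=C(OC)[C@H](c2cc(OC)c(OC)c(OC)c2)[C@H]1C | intermediate
22 | monovalent rhodium C4-alkoxide of 23, rhodium carrying 2,2'-bis(diphenylphosphino)biphenyl (not isolated) | C=CC[C@]12C[C@H](OC)[C@H](O[Rh-2]3[P+](c4ccccc4)(c4ccccc4)c4ccccc4-c4ccccc4[P+]3(c3ccccc3)c3ccccc3)[C@](OC)(C1=O)[C@H](c1cc(OC)c(OC)c(OC)c1)[C@H]2C | intermediate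
23 | (1R,3S,4S,5S,6S,7R)-1-allyl-4-hydroxy-3,5-dimethoxy-7-methyl-6-(3,4,5-trimethoxyphenyl)bicyclo[3.2.1]octan-8-one (overview numbering) | C=CC[C@]12C[C@H](OC)[C@H](O)[C@](OC)(C1=O)[C@H](c1cc(OC)c(OC)c(OC)c1)[C@H]2C | target

**Step count and risks**

Total: 13 steps. Longest linear sequence: 11 steps (1 to 23 through steps 1–4 and 7–13); the ring branch from 6 is 9 steps.

Step 13 (highest risk). The aryl–rhodium species may arylate the aldehyde instead of the hindered 2-methoxy enone. The rhodium enolate may be protonated before it reaches the aldehyde. C3 may epimerise in the aldehyde while a slow addition runs. The fallback uses known reactions only and sets out from 17, where the aldehyde is still masked. Copper-mediated conjugate addition of commercial 3,4,5-trimethoxyphenylmagnesium bromide (CuBr·SMe2, Me3SiCl, THF, −78 °C, aqueous work-up) should add the aryl group anti to the C7 methyl and give (3S,4R,5R)-5-allyl-5-[(2S)-3-[(tert-butyldiphenylsilyl)oxy]-2-methoxypropyl]-2-methoxy-4-methyl-3-(3,4,5-trimethoxyphenyl)cyclopentan-1-one F1 as a mixture at C5. Bu4NF/AcOH then gives the alcohol (3S,4R,5R)-5-allyl-5-[(2S)-3-hydroxy-2-methoxypropyl]-2-methoxy-4-methyl-3-(3,4,5-trimethoxyphenyl)cyclopentan-1-one F2, and Dess–Martin periodinane gives the keto aldehyde (3S,4R,5R)-5-allyl-2-methoxy-5-[(2S)-2-methoxy-3-oxopropyl]-4-methyl-3-(3,4,5-trimethoxyphenyl)cyclopentan-1-one F3. The ketone of F3 can enolise only at C5, and only that enolate reaches the aldehyde through a six-membered ring. An intramolecular aldol with catalytic DBU in CH2Cl2 at 0 °C, run under equilibrating conditions, should therefore close the same C4–C5 bond and return to 23, the alcohol hydrogen-bonded to the C8 ketone being the one expected to accumulate. The same last operation would also recover any uncyclised, protonated material from step 13.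

Step 7. The cross-conjugated cyclopentadienolate may be lost to proton transfer, self-condensation and O-alkylation before the β-branched triflate alkylates it on carbon. The fallback makes the C1–C2 bond by aldol addition, which is fast at −78 °C, and then removes the extra oxygen. It sets out from 4 and 9. Dess–Martin oxidation of 4 gives (R)-3-[(tert-butyldiphenylsilyl)oxy]-2-methoxypropanal F4. Its addition to the lithium dienolate 10 of 9 (THF, −78 °C) gives the aldol 5-[(2R)-3-[(tert-butyldiphenylsilyl)oxy]-1-hydroxy-2-methoxypropyl]-4-methylcyclopent-2-en-1-one F5 (4,5-trans, carbinol epimers). 1,1'-Thiocarbonyldiimidazole with DMAP converts it into the O-(imidazol-1-ylthiocarbonyl) derivative F6. Barton–McCombie deoxygenation (Bu3SnH, AIBN, toluene, 80 °C) then removes the C2 oxygen and returns to 11.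

Step 8. C-Allylation at the hindered, fully substituted α′-carbon may be slow, so that O-allylation and proton exchange between enolate and product compete. The fallback sets out from 11. The lithium dienolate 13 is trapped on oxygen with allyl chloroformate at −78 °C to give allyl (3R)-2-[(2S)-3-[(tert-butyldiphenylsilyl)oxy]-2-methoxypropyl]-3-methylcyclopenta-1,4-dien-1-yl carbonate F7, which is kept at or below 0 °C. Pd(PPh3)4 (zerovalent palladium) in THF at 0 °C should then bring about decarboxylative Tsuji allylation, in which the π-allylpalladium–enolate ion pair collapses at C1 anti to the C7 methyl, returning to 14.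

Further compounds
F1 | step 13 | (3S,4R,5R)-5-allyl-5-[(2S)-3-[(tert-butyldiphenylsilyl)oxy]-2-methoxypropyl]-2-methoxy-4-methyl-3-(3,4,5-trimethoxyphenyl)cyclopentan-1-one (C2 epimers of the ring) | C=CC[C@]1(C[C@H](OC)CO[Si](c2ccccc2)(c2ccccc2)C(C)(C)C)C(=O)C(OC)[C@H](c2cc(OC)c(OC)c(OC)c2)[C@H]1C
F2 | step 13 | (3S,4R,5R)-5-allyl-5-[(2S)-3-hydroxy-2-methoxypropyl]-2-methoxy-4-methyl-3-(3,4,5-trimethoxyphenyl)cyclopentan-1-one (C2 epimers of the ring) | C=CC[C@]1(C[C@H](OC)CO)C(=O)C(OC)[C@H](c2cc(OC)c(OC)c(OC)c2)[C@H]1C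
F3 | step 13 | (3S,4R,5R)-5-allyl-2-methoxy-5-[(2S)-2-methoxy-3-oxopropyl]-4-methyl-3-(3,4,5-trimethoxyphenyl)cyclopentan-1-one (C2 epimers of the ring) | C=CC[C@]1(C[C@H](OC)C=O)C(=O)C(OC)[C@H](c2cc(OC)c(OC)c(OC)c2)[C@H]1C
F4 | step 7 | (R)-3-[(tert-butyldiphenylsilyl)oxy]-2-methoxypropanal | O=C[C@H](OC)CO[Si](c1ccccc1)(c1ccccc1)C(C)(C)C
F5 | step 7 | 5-[(2R)-3-[(tert-butyldiphenylsilyl)oxy]-1-hydroxy-2-methoxypropyl]-4-methylcyclopent-2-en-1-one (4,5-trans, ring configuration as in 11, carbinol epimers) | O=C1C=C[C@@H](C)[C@@H]1C(O)[C@H](OC)CO[Si](c1ccccc1)(c1ccccc1)C(C)(C)C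
F6 | step 7 | O-(imidazol-1-ylthiocarbonyl) derivative of F5 | O=C1C=C[C@@H](C)[C@@H]1C(OC(=S)n1ccnc1)[C@H](OC)CO[Si](c1ccccc1)(c1ccccc1)C(C)(C)C
F7 | step 8 | allyl (3R)-2-[(2S)-3-[(tert-butyldiphenylsilyl)oxy]-2-methoxypropyl]-3-methylcyclopenta-1,4-dien-1-yl carbonate | C=CCOC(=O)OC1=C(C[C@H](OC)CO[Si](c2ccccc2)(c2ccccc2)C(C)(C)C)[C@H](C)C=C1
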